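**Retrosynthetic overview**
- Both pyranone rings are cut at O1–C2 and taken back to the dihydrochalcone level (C-2 = CH2), giving the acyclic (2S,3S)-2,3-bis(4-oxybenzyl)-1-(2,4-dihydroxyphenyl)-4-(2,4,6-trihydroxyphenyl)butane-1,4-dione 21.
- Enabling feature: C-2 and C-2'' are benzylic carbons para to a phenolic OH (the 4-hydroxyphenyl rings), and each lies five atoms (C2–C3–C4–C4a–C8a–O) from a phenolic oxygen ortho to the acyl group. DDQ oxidation to a p-quinone methide (dearomatised phenol) and 6-membered oxa-1,6-addition therefore rebuild each ring.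
- The C3–C3'' bond is the α,β-bond of a trans-α,β-dibenzyl-γ-butyrolactone 10 (temporary ring). Evans alkylation sets C-3 and trans-selective lactone benzylation sets C-3''. The lactone C=O becomes the hindered 2,4,6-trioxyaryl ketone; the lactone CH2O becomes an aldehyde and then the 2,4-dioxyaryl ketone.
- Ring order: γ-lactone (step 4, opened in step 7), then the pyranone ring of the 5,7-dihydroxy unit, then the pyranone ring of the 7-hydroxy unit (last). The last two both form in step 13; a TBS ether on the 4-hydroxybenzyl arm of the 7-hydroxy half fixes their order.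

Key step: step 13

Remark: the SMILES is read as the (2S,3R,2''S,3''R) isomer (both flavanone units 2,3-trans); 1,3,5-tris(benzyloxy)benzene and 4-(benzyloxy)benzyl bromide are taken as purchasable.

**Route**

Step 1
Reactants: 1 3-(4-hydroxyphenyl)propanoic acid
Product: 2 3-{4-[(tert-butyldimethylsilyl)oxy]phenyl}propanoic acid
Conditions: TBSCl (2.2 equiv), imidazole, DMF, rt; then AcOH–THF–H2O, rt
Reagents that add atoms: tert-butyldimethylsilyl chloride CC(C)(C)[Si](C)(C)Cl
Why: Silylation of both OH groups followed by selective hydrolysis of the labile silyl ester should leave the aryl silyl ether, which later keeps this ring from being oxidised.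

Step 2
Reactants: 2 3-{4-[(tert-butyldimethylsilyl)oxy]phenyl}propanoic acid; 3 (R)-4-benzyl-1,3-oxazolidin-2-one
Product: 4 (4R)-4-benzyl-3-(3-{4-[(tert-butyldimethylsilyl)oxy]phenyl}propanoyl)-1,3-oxazolidin-2-one
Conditions: PivCl, Et3N, THF, −20 °C; then 3, LiCl, −20 °C → rt
Reagents that add atoms: none
Why: N-acylation of the oxazolidinone through the pivaloyl mixed anhydride is a standard way to attach an Evans auxiliary and forms no stereocentre.

Step 3
Reactants: 4 (4R)-4-benzyl-3-(3-{4-[(tert-butyldimethylsilyl)oxy]phenyl}propanoyl)-1,3-oxazolidin-2-one; 5 tert-butyl bromoacetate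
Product: 6 tert-butyl (3S)-4-[(4R)-4-benzyl-2-oxo-1,3-oxazolidin-3-yl]-3-{4-[(tert-butyldimethylsilyl)oxy]benzyl}-4-oxobutanoate
Conditions: NaHMDS, THF, −78 °C; then 5, −78 → −40 °C
Reagents that add atoms: none
Why: Evans asymmetric alkylation, in which the chelated Z-sodium enolate is alkylated on the face opposite the 4-benzyl group of the (R)-auxiliary, should set the future C-3 as (S).

Step 4
Reactants: 6 tert-butyl (3S)-4-[(4R)-4-benzyl-2-oxo-1,3-oxazolidin-3-yl]-3-{4-[(tert-butyldimethylsilyl)oxy]benzyl}-4-oxobutanoate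
Product: 8 (4S)-4-{4-[(tert-butyldimethylsilyl)oxy]benzyl}oxolan-2-one, via hydroxy ester 7 (not isolated)
Conditions: LiBH4, MeOH (1 equiv), Et2O, 0 °C; then p-TsOH·H2O (cat.), toluene, 60 °C
Reagents that add atoms: none
Why: Chemoselective borohydride reduction of the imide carbonyl in the presence of the tert-butyl ester releases the auxiliary, and acid-catalysed lactonisation then gives the β-benzyl-γ-butyrolactone without touching the stereocentre.

Step 5
Reactants: 8 (4S)-4-{4-[(tert-butyldimethylsilyl)oxy]benzyl}oxolan-2-one; 9 4-(benzyloxy)benzyl bromide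
Product: 10 (3S,4S)-3-[4-(benzyloxy)benzyl]-4-{4-[(tert-butyldimethylsilyl)oxy]benzyl}oxolan-2-one
Conditions: LDA, THF, −78 °C; then 9, DMPU, −78 → −30 °C
Reagents that add atoms: none
Why: Alkylation of the lactone lithium enolate anti to the C-4 substituent (the classical trans-α,β-dibenzylbutyrolactone construction) should set the future C-3'' as (S), trans to C-3.

Step 6
Reactants: 11 1,3,5-tris(benzyloxy)benzene
Product: 12 2-bromo-1,3,5-tris(benzyloxy)benzene
Conditions: NBS (1.0 equiv), CH2Cl2, −40 → 0 °C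
Reagents that add atoms: N-bromosuccinimide O=C1CCC(=O)N1Br
Why: Electrophilic aromatic bromination of the strongly activated arene, whose three free positions are equivalent, should stop at the monobromide with one equivalent of NBS.

Step 7
Reactants: 12 2-bromo-1,3,5-tris(benzyloxy)benzene; 10 (3S,4S)-3-[4-(benzyloxy)benzyl]-4-{4-[(tert-butyldimethylsilyl)oxy]benzyl}oxolan-2-one
Product: 14 (2S,3S)-2-[4-(benzyloxy)benzyl]-3-{4-[(tert-butyldimethylsilyl)oxy]benzyl}-4-hydroxy-1-[2,4,6-tris(benzyloxy)phenyl]butan-1-one, via aryllithium 13 (not isolated)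
Conditions: 12, n-BuLi, THF, −78 °C; then 10, −78 → −40 °C; then H2O
Reagents that add atoms: none
Why: Bromine–lithium exchange and addition of the aryllithium to the lactone carbonyl should stop at mono-addition because the tetrahedral lithium hemiketal persists until the quench and the resulting 2,6-disubstituted aryl ketone is too shielded to add again.

Step 8
Reactants: 14 (2S,3S)-2-[4-(benzyloxy)benzyl]-3-{4-[(tert-butyldimethylsilyl)oxy]benzyl}-4-hydroxy-1-[2,4,6-tris(benzyloxy)phenyl]butan-1-one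
Product: 15 (2S,3S)-3-[4-(benzyloxy)benzyl]-2-{4-[(tert-butyldimethylsilyl)oxy]benzyl}-4-oxo-4-[2,4,6-tris(benzyloxy)phenyl]butanal
Conditions: Dess–Martin periodinane, CH2Cl2, 0 °C → rt
Reagents that add atoms: none
Why: Dess–Martin oxidation of the primary alcohol under nearly neutral conditions should give the aldehyde with little risk to the α-stereocentre.

Step 9
Reactants: 16 4-bromobenzene-1,3-diol
Product: 17 2,4-bis(benzyloxy)-1-bromobenzene
Conditions: BnBr (2.2 equiv), K2CO3, DMF, 50 °C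
Reagents that add atoms: benzyl bromide BrCc1ccccc1
Why: Williamson etherification of both phenols is routine for this substrate.

Step 10
Reactants: 17 2,4-bis(benzyloxy)-1-bromobenzene; 15 (2S,3S)-3-[4-(benzyloxy)benzyl]-2-{4-[(tert-butyldimethylsilyl)oxy]benzyl}-4-oxo-4-[2,4,6-tris(benzyloxy)phenyl]butanal
Product: 19 (2S,3S)-4-[2,4-bis(benzyloxy)phenyl]-2-[4-(benzyloxy)benzyl]-3-{4-[(tert-butyldimethylsilyl)oxy]benzyl}-4-hydroxy-1-[2,4,6-tris(benzyloxy)phenyl]butan-1-one (both C-4 epimers), via aryllithium 18 (not isolated)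
Conditions: 17, n-BuLi, THF, −78 °C; then 15, −78 °C; then H2O
Reagents that add atoms: none
Why: 1,2-Addition of an aryllithium to an aldehyde at −78 °C should be chemoselective over the shielded 2,6-disubstituted aryl ketone, and the new carbinol centre is inconsequential because it is oxidised next.

Step 11
Reactants: 19 (2S,3S)-4-[2,4-bis(benzyloxy)phenyl]-2-[4-(benzyloxy)benzyl]-3-{4-[(tert-butyldimethylsilyl)oxy]benzyl}-4-hydroxy-1-[2,4,6-tris(benzyloxy)phenyl]butan-1-one
Product: 20 (2S,3S)-1-[2,4-bis(benzyloxy)phenyl]-3-[4-(benzyloxy)benzyl]-2-{4-[(tert-butyldimethylsilyl)oxy]benzyl}-4-[2,4,6-tris(benzyloxy)phenyl]butane-1,4-dione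
Conditions: Dess–Martin periodinane, CH2Cl2, rt
Reagents that add atoms: none
Why: Dess–Martin oxidation of the benzylic alcohol should give the aryl ketone under conditions that do not enolise the two α-stereocentres.

Step 12
Reactants: 20 (2S,3S)-1-[2,4-bis(benzyloxy)phenyl]-3-[4-(benzyloxy)benzyl]-2-{4-[(tert-butyldimethylsilyl)oxy]benzyl}-4-[2,4,6-tris(benzyloxy)phenyl]butane-1,4-dione
Product: 21 (2S,3S)-2-{4-[(tert-butyldimethylsilyl)oxy]benzyl}-1-(2,4-dihydroxyphenyl)-3-(4-hydroxybenzyl)-4-(2,4,6-trihydroxyphenyl)butane-1,4-dione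
Conditions: H2 (1 atm), 10% Pd/C, EtOAc–EtOH, rt
Reagents that add atoms: none
Why: Neutral hydrogenolysis should remove the six benzyl ethers while the aryl silyl ether is inert, leaving exactly one 4-oxybenzyl ring masked.

Step 13
Reactants: 21 (2S,3S)-2-{4-[(tert-butyldimethylsilyl)oxy]benzyl}-1-(2,4-dihydroxyphenyl)-3-(4-hydroxybenzyl)-4-(2,4,6-trihydroxyphenyl)butane-1,4-dione
Product: 26 (2S,3R)-3-[(2S,3R)-5,7-dihydroxy-2-(4-hydroxyphenyl)-4-oxochroman-3-yl]-7-hydroxy-2-(4-hydroxyphenyl)chroman-4-one, via first quinone methide 22 (not isolated), via monoflavanone silyl ether 23 (not isolated), via monoflavanone phenol 24 (not isolated), via second quinone methide 25 (not isolated)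
Conditions: DDQ (1.05 equiv), MeCN, 0 °C; then 48% aq. HF, 20 °C; then DDQ (1.05 equiv), 0 °C (one pot)
Reagents that add atoms: none
Why: Proposed new method: DDQ forms a charge-transfer complex with the only free 4-alkylphenol of 21 and removes a hydride from its benzylic CH2 to give p-quinone methide 22, whose exocyclic carbon is captured by a free ortho-hydroxyl of the phloroglucinol ketone (6-exo-trig oxa-1,6-addition that rearomatises the phenol) to close the pyranone ring of the 5,7-dihydroxy half (23); HF then unmasks the second phenol (24) and the second equivalent of DDQ repeats the sequence via 25, the ortho-hydroxyl of the resorcinol ketone closing the last pyranone ring by the same 6-exo-trig oxa-1,6-addition. The closest known reaction types are the DDQ oxidative cyclisation of 1-(2-hydroxyaryl)-3-(4-hydroxyaryl)propanes to flavans and the solvent capture of DDQ-generated p-quinone methides of 4-alkylphenols; not yet shown are the use on a β-aryl ketone with an epimerisable α-stereocentre and the programmed double closure. Each new stereocentre (C-2'' first, then C-2) is controlled by the neighbouring pre-set centre (C-3'' or C-3): the chair-like transition state with the aryl group and the C-3 substituent both pseudo-equatorial gives the 2,3-trans ring, which should also be the thermodynamic isomer because capture is reversible under the acidic conditions. The step needs (i) order of closure, secured by the TBS ether because DDQ attacks only the ring with a free phenolic OH, (ii) site selectivity of the second oxidation for the ArCH2 group over the C-2''–H of the ring already formed, secured by the deactivating aryloxy/acyl environment of that C–H, and (iii) capture of each quinone methide faster than its tautomerisation to the α-substituted chalcone, secured by six-membered intramolecular delivery of the phenol and the absence of base.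

**Compound list**

1 | 3-(4-hydroxyphenyl)propanoic acid | OC(=O)CCc1ccc(O)cc1 | starting material
2 | 3-{4-[(tert-butyldimethylsilyl)oxy]phenyl}propanoic acid | OC(=O)CCc1ccc(O[Si](C)(C)C(C)(C)C)cc1 | intermediate
3 | (R)-4-benzyl-1,3-oxazolidin-2-one | O=C1N[C@H](Cc2ccccc2)CO1 | starting material
4 | (4R)-4-benzyl-3-(3-{4-[(tert-butyldimethylsilyl)oxy]phenyl}propanoyl)-1,3-oxazolidin-2-one | O=C(CCc1ccc(O[Si](C)(C)C(C)(C)C)cc1)N1[C@H](Cc2ccccc2)COC1=O | intermediate
5 | tert-butyl bromoacetate | CC(C)(C)OC(=O)CBr | starting material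
6 | tert-butyl (3S)-4-[(4R)-4-benzyl-2-oxo-1,3-oxazolidin-3-yl]-3-{4-[(tert-butyldimethylsilyl)oxy]benzyl}-4-oxobutanoate | CC(C)(C)OC(=O)C[C@H](Cc1ccc(O[Si](C)(C)C(C)(C)C)cc1)C(=O)N1[C@H](Cc2ccccc2)COC1=O | intermediate
7 | tert-butyl (3S)-3-{4-[(tert-butyldimethylsilyl)oxy]benzyl}-4-hydroxybutanoate | CC(C)(C)OC(=O)C[C@H](Cc1ccc(O[Si](C)(C)C(C)(C)C)cc1)CO | intermediate
8 | (4S)-4-{4-[(tert-butyldimethylsilyl)oxy]benzyl}oxolan-2-one | O=C1C[C@H](Cc2ccc(O[Si](C)(C)C(C)(C)C)cc2)CO1 | intermediate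
9 | 4-(benzyloxy)benzyl bromide | BrCc1ccc(OCc2ccccc2)cc1 | starting material
10 | (3S,4S)-3-[4-(benzyloxy)benzyl]-4-{4-[(tert-butyldimethylsilyl)oxy]benzyl}oxolan-2-one (trans) | O=C1OC[C@@H](Cc2ccc(O[Si](C)(C)C(C)(C)C)cc2)[C@@H]1Cc1ccc(OCc2ccccc2)cc1 | intermediate
11 | 1,3,5-tris(benzyloxy)benzene | c1ccc(COc2cc(OCc3ccccc3)cc(OCc3ccccc3)c2)cc1 | starting material
12 | 2-bromo-1,3,5-tris(benzyloxy)benzene | Brc1c(OCc2ccccc2)cc(OCc2ccccc2)cc1OCc1ccccc1 | intermediate
13 | [2,4,6-tris(benzyloxy)phenyl]lithium | [Li]c1c(OCc2ccccc2)cc(OCc2ccccc2)cc1OCc1ccccc1 | intermediate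
14 | (2S,3S)-2-[4-(benzyloxy)benzyl]-3-{4-[(tert-butyldimethylsilyl)oxy]benzyl}-4-hydroxy-1-[2,4,6-tris(benzyloxy)phenyl]butan-1-one | OC[C@@H](Cc1ccc(O[Si](C)(C)C(C)(C)C)cc1)[C@H](Cc1ccc(OCc2ccccc2)cc1)C(=O)c1c(OCc2ccccc2)cc(OCc2ccccc2)cc1OCc1ccccc1 | intermediate
15 | (2S,3S)-3-[4-(benzyloxy)benzyl]-2-{4-[(tert-butyldimethylsilyl)oxy]benzyl}-4-oxo-4-[2,4,6-tris(benzyloxy)phenyl]butanal | O=C[C@@H](Cc1ccc(O[Si](C)(C)C(C)(C)C)cc1)[C@H](Cc1ccc(OCc2ccccc2)cc1)C(=O)c1c(OCc2ccccc2)cc(OCc2ccccc2)cc1OCc1ccccc1 | intermediate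
16 | 4-bromobenzene-1,3-diol (4-bromoresorcinol) | Oc1ccc(Br)c(O)c1 | starting material
17 | 2,4-bis(benzyloxy)-1-bromobenzene | Brc1ccc(OCc2ccccc2)cc1OCc1ccccc1 | intermediate
18 | [2,4-bis(benzyloxy)phenyl]lithium | [Li]c1ccc(OCc2ccccc2)cc1OCc1ccccc1 | intermediate
19 | (2S,3S)-4-[2,4-bis(benzyloxy)phenyl]-2-[4-(benzyloxy)benzyl]-3-{4-[(tert-butyldimethylsilyl)oxy]benzyl}-4-hydroxy-1-[2,4,6-tris(benzyloxy)phenyl]butan-1-one (both C-4 epimers) | OC(c1ccc(OCc2ccccc2)cc1OCc1ccccc1)[C@@H](Cc1ccc(O[Si](C)(C)C(C)(C)C)cc1)[C@H](Cc1ccc(OCc2ccccc2)cc1)C(=O)c1c(OCc2ccccc2)cc(OCc2ccccc2)cc1OCc1ccccc1 | intermediate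
20 | (2S,3S)-1-[2,4-bis(benzyloxy)phenyl]-3-[4-(benzyloxy)benzyl]-2-{4-[(tert-butyldimethylsilyl)oxy]benzyl}-4-[2,4,6-tris(benzyloxy)phenyl]butane-1,4-dione | O=C(c1ccc(OCc2ccccc2)cc1OCc1ccccc1)[C@@H](Cc1ccc(O[Si](C)(C)C(C)(C)C)cc1)[C@H](Cc1ccc(OCc2ccccc2)cc1)C(=O)c1c(OCc2ccccc2)cc(OCc2ccccc2)cc1OCc1ccccc1 | intermediate
21 | (2S,3S)-2-{4-[(tert-butyldimethylsilyl)oxy]benzyl}-1-(2,4-dihydroxyphenyl)-3-(4-hydroxybenzyl)-4-(2,4,6-trihydroxyphenyl)butane-1,4-dione | O=C(c1ccc(O)cc1O)[C@@H](Cc1ccc(O[Si](C)(C)C(C)(C)C)cc1)[C@H](Cc1ccc(O)cc1)C(=O)c1c(O)cc(O)cc1O | intermediate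
22 | p-quinone methide of 21 (the 4-hydroxybenzyl arm next to the trihydroxyphenyl ketone is now a 4-methylidenecyclohexa-2,5-dien-1-one; both α-centres as in 21) | O=C(c1ccc(O)cc1O)[C@@H](Cc1ccc(O[Si](C)(C)C(C)(C)C)cc1)[C@H](C=C1C=CC(=O)C=C1)C(=O)c1c(O)cc(O)cc1O | intermediate
23 | (2S,3R)-3-[(2S)-3-{4-[(tert-butyldimethylsilyl)oxy]phenyl}-1-(2,4-dihydroxyphenyl)-1-oxopropan-2-yl]-5,7-dihydroxy-2-(4-hydroxyphenyl)chroman-4-one | O=C(c1ccc(O)cc1O)[C@@H](Cc1ccc(O[Si](C)(C)C(C)(C)C)cc1)[C@H]1C(=O)c2c(O)cc(O)cc2O[C@@H]1c1ccc(O)cc1 | intermediate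
24 | (2S,3R)-3-[(2S)-1-(2,4-dihydroxyphenyl)-3-(4-hydroxyphenyl)-1-oxopropan-2-yl]-5,7-dihydroxy-2-(4-hydroxyphenyl)chroman-4-one | O=C(c1ccc(O)cc1O)[C@@H](Cc1ccc(O)cc1)[C@H]1C(=O)c2c(O)cc(O)cc2O[C@@H]1c1ccc(O)cc1 | intermediate
25 | p-quinone methide of 24 (the remaining 4-hydroxybenzyl arm is now a 4-methylidenecyclohexa-2,5-dien-1-one; other centres as in 24) | O=C(c1ccc(O)cc1O)[C@@H](C=C1C=CC(=O)C=C1)[C@H]1C(=O)c2c(O)cc(O)cc2O[C@@H]1c1ccc(O)cc1 | intermediate
26 | (2S,3R)-3-[(2S,3R)-5,7-dihydroxy-2-(4-hydroxyphenyl)-4-oxochroman-3-yl]-7-hydroxy-2-(4-hydroxyphenyl)chroman-4-one (CNP0138443.1) | O=C1c2ccc(O)cc2O[C@H](c2ccc(O)cc2)[C@H]1[C@H]1C(=O)c2c(O)cc(O)cc2O[C@@H]1c1ccc(O)cc1 | target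

**Step count and risks**

Total step count: 13. Longest linear sequence: 11 (steps 1–5, 7, 8, 10–13); steps 6 and 9 prepare the two aryl bromides.

Steps most likely to fail:

1. Step 13 (proposed new method). A quinone methide may lose its α-hydrogen (tautomerisation to the α-substituted chalcone) faster than the ortho-hydroxyl captures it, which would erase the C-3 or C-3'' configuration. The second portion of DDQ may also dehydrogenate the flavanone ring already formed. The fallback uses known chemistry and separates oxidation from ring closure. It sets out from 21. DDQ in methanol (the known benzylic methoxylation of 4-alkylphenols, in which the solvent captures the quinone methide at once) should give the benzylic methyl ether F1. Catalytic TsOH in MeCN should then exchange the methoxy group for the phenolic oxygen (acid-mediated SN1 etherification of a p-hydroxybenzyl ether, thermodynamic 2,3-trans) to give 23, which is now isolated. Aqueous HF gives 24. The same two operations on 24 should give the benzylic methyl ether F2 and then the target, so the fallback rejoins the route at 26.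

2. Step 7. The hindered aryllithium may deprotonate the α-branched lactone instead of adding to it, returning 10 or its cis epimer. The fallback sets out from 10. DIBAL-H (toluene, −78 °C) should give the lactol F3. Aryllithium 13 (2.2 equiv) then adds to the open hydroxy-aldehyde form, which is far more electrophilic than the lactone, to give the diol F4. Dess–Martin oxidation of both carbinols gives keto-aldehyde 15, where the route is rejoined; 14 and step 8 are bypassed.

3. Step 10. The basic aryllithium may enolise the aldehyde, which would epimerise the α-stereocentre and lower conversion. The fallback sets out from 14. TEMPO/PhI(OAc)2 in MeCN–H2O should give the keto acid F5, and EDC with MeONHMe·HCl the Weinreb amide F6. Acyl substitution with aryllithium 18 at −78 °C then gives diketone 20 directly, where the route is rejoined; 15, 19 and step 11 are bypassed.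

**Further compounds**

F1 | step 13 | (2S,3R)-2-{4-[(tert-butyldimethylsilyl)oxy]benzyl}-1-(2,4-dihydroxyphenyl)-3-[(4-hydroxyphenyl)(methoxy)methyl]-4-(2,4,6-trihydroxyphenyl)butane-1,4-dione (both epimers at the methoxy carbon) | O=C(c1ccc(O)cc1O)[C@@H](Cc1ccc(O[Si](C)(C)C(C)(C)C)cc1)[C@H](C(OC)c1ccc(O)cc1)C(=O)c1c(O)cc(O)cc1O
F2 | step 13 | (2S,3R)-3-[(2R)-1-(2,4-dihydroxyphenyl)-3-(4-hydroxyphenyl)-3-methoxy-1-oxopropan-2-yl]-5,7-dihydroxy-2-(4-hydroxyphenyl)chroman-4-one (both epimers at the methoxy carbon) | O=C(c1ccc(O)cc1O)[C@@H](C(OC)c1ccc(O)cc1)[C@H]1C(=O)c2c(O)cc(O)cc2O[C@@H]1c1ccc(O)cc1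
F3 | step 7 | (3S,4S)-3-[4-(benzyloxy)benzyl]-4-{4-[(tert-butyldimethylsilyl)oxy]benzyl}oxolan-2-ol (both anomers) | OC1OC[C@@H](Cc2ccc(O[Si](C)(C)C(C)(C)C)cc2)[C@@H]1Cc1ccc(OCc2ccccc2)cc1
F4 | step 7 | (2S,3S)-2-[4-(benzyloxy)benzyl]-3-{4-[(tert-butyldimethylsilyl)oxy]benzyl}-1-[2,4,6-tris(benzyloxy)phenyl]butane-1,4-diol (both C-1 epimers) | OC[C@@H](Cc1ccc(O[Si](C)(C)C(C)(C)C)cc1)[C@H](Cc1ccc(OCc2ccccc2)cc1)C(O)c1c(OCc2ccccc2)cc(OCc2ccccc2)cc1OCc1ccccc1
F5 | step 10 | (2S,3S)-3-[4-(benzyloxy)benzyl]-2-{4-[(tert-butyldimethylsilyl)oxy]benzyl}-4-oxo-4-[2,4,6-tris(benzyloxy)phenyl]butanoic acid | OC(=O)[C@@H](Cc1ccc(O[Si](C)(C)C(C)(C)C)cc1)[C@H](Cc1ccc(OCc2ccccc2)cc1)C(=O)c1c(OCc2ccccc2)cc(OCc2ccccc2)cc1OCc1ccccc1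
F6 | step 10 | (2S,3S)-3-[4-(benzyloxy)benzyl]-2-{4-[(tert-butyldimethylsilyl)oxy]benzyl}-N-methoxy-N-methyl-4-oxo-4-[2,4,6-tris(benzyloxy)phenyl]butanamide | CON(C)C(=O)[C@@H](Cc1ccc(O[Si](C)(C)C(C)(C)C)cc1)[C@H](Cc1ccc(OCc2ccccc2)cc1)C(=O)c1c(OCc2ccccc2)cc(OCc2ccccc2)cc1OCc1ccccc1
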